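**Plan**

Locants: chroman half O1, C2–C4, C4a, C5–C8, C8a (its benzene ring is ring B); chromene half carries primed locants (ring A).

1. Cuts, in retrosynthetic order: the three O–Si bonds; O1–C8a (chroman pyran ring); the two C2–CH3 bonds; C4–C6'; then in each half the aryl–prenyl bond and the aryl–CH2CH2Ar bond (B-alkyl Suzuki, both from one alkylborane 4).
2. Forward: ring A gets its pyran first (enal annulation of resorcinol 6) and then the 8'-prenyl group (Claisen–Cope). Ring B is built as enal 16, still without oxygen at C8a. The halves are joined at C4–C6' with closure of a lactol on O5', which is oxidised and opened with MeMgBr. The chroman ring is closed last.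
3. Enabling feature: in ring B the free hydroxyl at C5 is para to the prenyl-bearing C8 and meta to C8a–H. Oxidation places methoxy on C8 and turns ring B into a cyclohexa-2,5-dienone whose enone β-carbon is C8a, within reach of the tertiary hydroxyl (O1–C2–C3–C4–C4a–C8a). Loss of methanol from C8 returns the arene with O1 on C8a and OH on C5.
4. Stereochemistry: the single stereocentre C4 is set in step 12 by the (S)-diarylprolinol silyl ether (face of the iminium ion) and is not touched afterwards.

Key step: step 17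

Remark: prenyl = 3-methylbut-2-en-1-yl; TIPS = triisopropylsilyl; TBS = tert-butyldimethylsilyl; ArE = 2-[4-(triisopropylsilyloxy)phenyl]ethyl; fod = 6,6,7,7,8,8,8-heptafluoro-2,2-dimethyloctane-3,5-dionate. Alkylborane 4 is assumed to keep as a THF solution under argon, so that one batch serves steps 3 and 8. Lactol 18 is carried on as its mixture of anomers. The C4 descriptor changes from S to R in step 17 only because ring B gains CIP priority; the geometry is unchanged.

**Route**

Step 1
Reactants: 1 4-vinylphenyl acetate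
Product: 3 triisopropyl(4-vinylphenoxy)silane, via 4-vinylphenol 2 (not isolated)
Conditions: K2CO3 (cat.), MeOH, 0 °C; extractive work-up; TIPSCl, imidazole, CH2Cl2, 0 °C to rt
Reagents that add atoms: chlorotriisopropylsilane, CC(C)[Si](Cl)(C(C)C)C(C)C
Why: Base-catalysed transesterification followed by silylation of the crude phenol avoids isolating polymerisation-prone 2, and the TIPS ether is chosen because it should withstand the basic couplings of steps 3 and 8.

Step 2
Reactants: 3 triisopropyl(4-vinylphenoxy)silane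
Product: 4 9-ArE-9-borabicyclo[3.3.1]nonane
Conditions: 9-BBN (1.05 equiv), THF, 0 °C to rt, under argon; kept as a THF stock solution and divided between steps 3 and 8
Reagents that add atoms: 9-borabicyclo[3.3.1]nonane, B1C2CCCC1CCC2
Why: Anti-Markovnikov hydroboration of the styrene with the bulky dialkylborane places boron on the terminal carbon, and the B-alkyl-9-BBN product should be stable in solution under inert gas.

Step 3
Reactants: 4 9-ArE-9-borabicyclo[3.3.1]nonane; 5 5-bromobenzene-1,3-diol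
Product: 6 5-ArE-benzene-1,3-diol
Conditions: 4 (THF solution, 1.2 equiv), PdCl2(dppf) (3 mol%), K3PO4 (aq.), DMF, 60 °C
Reagents that add atoms: none
Why: B-alkyl Suzuki–Miyaura coupling of the alkylborane with the aryl bromide should install the arylethyl chain without protection of the resorcinol.

Step 4
Reactants: 6 5-ArE-benzene-1,3-diol
Product: 7 7-ArE-2,2-dimethyl-2H-chromen-5-ol
Conditions: 3-methylbut-2-enal (1.1 equiv), ethylenediammonium diacetate (10 mol%), toluene, reflux
Reagents that add atoms: 3-methylbut-2-enal, CC(C)=CC=O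
Why: Chromene annulation (Knoevenagel-type condensation at the ring carbon between the two hydroxyls, then oxa-6π electrocyclisation of the ortho-quinone methide) should give one 2H-chromene because the resorcinol is symmetric and either hydroxyl closes the same ring.

Step 5
Reactants: 7 7-ArE-2,2-dimethyl-2H-chromen-5-ol
Product: 8 7-ArE-2,2-dimethyl-5-(prenyloxy)-2H-chromene
Conditions: prenyl bromide, K2CO3, acetone, reflux
Reagents that add atoms: 1-bromo-3-methylbut-2-ene, CC(C)=CCBr
Why: Williamson ether synthesis at the only free phenol.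

Step 6
Reactants: 8 7-ArE-2,2-dimethyl-5-(prenyloxy)-2H-chromene
Product: 10 7-ArE-2,2-dimethyl-8-prenyl-2H-chromen-5-ol, via ortho-dienone 9 (not isolated)
Conditions: Eu(fod)3 (10 mol%), CHCl3, 60 °C, sealed tube
Reagents that add atoms: none
Why: Tandem aromatic Claisen–Cope rearrangement, in which the [3,3] shift to C6 gives dienone 9 and a second [3,3] shift carries the 1,1-dimethylallyl group on to C8 (para to O5, the other ortho carbon C4a being blocked), the course known for 5-prenyloxyflavanones under this Lewis acid.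

Step 7
Reactants: 11 4-bromo-3-chlorophenol
Product: 12 3-chloro-4-prenylphenol
Conditions: prenylboronic acid pinacol ester (1.05 equiv), [PdCl2(IPent)(3-chloropyridine)] (2 mol%; IPent = 1,3-bis[2,6-di(pentan-3-yl)phenyl]imidazol-2-ylidene), KOH (aq.), THF, 65 °C
Reagents that add atoms: 3-methylbut-2-enylboronic acid pinacol ester, CC(C)=CCB1OC(C)(C)C(C)(C)O1
Why: Suzuki–Miyaura allylation, in which the bulky carbene ligand should favour the linear (α) prenyl product and the C–Br bond reacts before the C–Cl bond.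

Step 8
Reactants: 12 3-chloro-4-prenylphenol; 4 9-ArE-9-borabicyclo[3.3.1]nonane
Product: 13 3-ArE-4-prenylphenol
Conditions: 4 (THF solution, 1.3 equiv), Pd(OAc)2 (3 mol%), SPhos (6 mol%), K3PO4·H2O, THF, 65 °C
Reagents that add atoms: none
Why: B-alkyl Suzuki–Miyaura coupling of the aryl chloride, enabled by the electron-rich biaryl phosphine, with the trisubstituted prenyl alkene inert to the preformed alkylborane.

Step 9
Reactants: 13 3-ArE-4-prenylphenol
Product: 14 4-ArE-2-hydroxy-5-prenylbenzaldehyde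
Conditions: MgCl2, Et3N, (CH2O)n, MeCN, reflux
Reagents that add atoms: paraformaldehyde (as formaldehyde), C=O
Why: Magnesium phenoxide-directed ortho-formylation (Casnati–Skattebøl) is specific for the position ortho to OH and should take the open one, the other being flanked by the arylethyl group.

Step 10
Reactants: 14 4-ArE-2-hydroxy-5-prenylbenzaldehyde
Product: 15 2-(allyloxy)-4-ArE-5-prenylbenzaldehyde
Conditions: allyl bromide, K2CO3, DMF, rt
Reagents that add atoms: allyl bromide, C=CCBr
Why: Williamson etherification masks the ring B phenol with a group removable under neutral conditions, so that the lactol of step 12 can form only on ring A.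

Step 11
Reactants: 15 2-(allyloxy)-4-ArE-5-prenylbenzaldehyde
Product: 16 (E)-3-[2-(allyloxy)-4-ArE-5-prenylphenyl]prop-2-enal
Conditions: Ph3P=CHCHO, toluene, 80 °C
Reagents that add atoms: (triphenylphosphoranylidene)acetaldehyde, O=CC=P(c1ccccc1)(c1ccccc1)c1ccccc1
Why: Wittig olefination with the stabilised formyl ylide should give the (E)-enal.

Step 12
Reactants: 10 7-ArE-2,2-dimethyl-8-prenyl-2H-chromen-5-ol; 16 (E)-3-[2-(allyloxy)-4-ArE-5-prenylphenyl]prop-2-enal
Product: 18 (4S)-4-[2-(allyloxy)-4-ArE-5-prenylphenyl]-5-ArE-8,8-dimethyl-6-prenyl-3,4-dihydro-2H,8H-pyrano[2,3-f]chromen-2-ol, via hydroxy aldehyde 17 (not isolated)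
Conditions: (S)-α,α-diphenylprolinol trimethylsilyl ether (20 mol%), PhCO2H (20 mol%), toluene, 0 °C to rt
Reagents that add atoms: none
Why: Iminium-catalysed Friedel–Crafts alkylation–hemiacetalisation, in which C6 of 10 (its only free ring carbon, ortho to OH and para to the pyran oxygen) adds to the β-carbon of the (E)-iminium ion on the face opposite the diphenyl(silyloxy)methyl group of the (S)-catalyst, setting the diarylmethine centre as S, and closure of aldehyde 17 onto O5 pulls the addition forward.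

Step 13
Reactants: 18 the lactol of step 12
Product: 19 (4S)-4-[2-(allyloxy)-4-ArE-5-prenylphenyl]-5-ArE-8,8-dimethyl-6-prenyl-3,4-dihydro-2H,8H-pyrano[2,3-f]chromen-2-one
Conditions: [N(n-Pr)4][RuO4] (5 mol%), N-methylmorpholine N-oxide, 4 Å MS, CH2Cl2, rt
Reagents that add atoms: none
Why: Perruthenate/N-oxide oxidation (Ley–Griffith) of a lactol to the lactone, with no free phenol or other alcohol present.

Step 14
Reactants: 19 the lactone of step 13
Product: 21 (4S)-4-[2-(allyloxy)-4-ArE-5-prenylphenyl]-4-(7-ArE-5-hydroxy-2,2-dimethyl-8-prenyl-2H-chromen-6-yl)-2-methylbutan-2-ol, via methyl ketone 20 (not isolated)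
Conditions: MeMgBr (4 equiv), THF, 0 °C to rt; aq. NH4Cl
Reagents that add atoms: methylmagnesium bromide, C[Mg]Br
Why: Double Grignard addition to the aryl ester by way of ketone 20 should give the tertiary alcohol and free O5', the stereocentre being β to the carbonyl and not epimerisable.

Step 15
Reactants: 21 the diol of step 14
Product: 22 (4S)-4-[2-(allyloxy)-4-ArE-5-prenylphenyl]-4-[7-ArE-5-(tert-butyldimethylsilyloxy)-2,2-dimethyl-8-prenyl-2H-chromen-6-yl]-2-methylbutan-2-ol
Conditions: TBSCl, imidazole, DMF, 40 °C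
Reagents that add atoms: tert-butyldimethylsilyl chloride, CC(C)(C)[Si](C)(C)Cl
Why: Silylation of the phenol (the tertiary alcohol is inert to these conditions) protects ring A against the oxidant of step 17.

Step 16
Reactants: 22 the silyl ether of step 15
Product: 23 (4S)-4-(4-ArE-2-hydroxy-5-prenylphenyl)-4-[7-ArE-5-(tert-butyldimethylsilyloxy)-2,2-dimethyl-8-prenyl-2H-chromen-6-yl]-2-methylbutan-2-ol
Conditions: Pd(PPh3)4 (5 mol%), morpholine, THF, rt
Reagents that add atoms: none
Why: Tsuji–Trost-type deallylation with zerovalent palladium and morpholine as allyl acceptor should free the ring B phenol without touching the C-prenyl groups or the silyl ethers.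

Step 17
Reactants: 23 the phenol of step 16
Product: 26 (4R)-7-ArE-4-[7-ArE-5-(tert-butyldimethylsilyloxy)-2,2-dimethyl-8-prenyl-2H-chromen-6-yl]-2,2-dimethyl-8-prenylchroman-5-ol, via dienone 24 (not isolated), via dienol adduct 25 (not isolated)
Conditions: PhI(OAc)2 (1.05 equiv), MeOH, 0 °C; evaporate; (PhO)2P(O)OH (10 mol%), CH2Cl2, 0 °C to rt
Reagents that add atoms: none
Why: Proposed new method: the hypervalent iodine reagent oxidises the only free phenol (ring B) and methanol is captured at the alkylated para carbon C8, giving 4-methoxycyclohexa-2,5-dienone 24 in which C8a has become the β-carbon of an enone; under Brønsted acid the tertiary hydroxyl should add to C8a (oxa-Michael addition, 6-endo-trig, ring O1–C2–C3–C4–C4a–C8a) to give dienol 25, and ionisation of the tertiary allylic methoxy group at C8 followed by loss of the C8a proton restores the arene as the 5-hydroxychroman. The closest known reaction types are the acid-promoted conjugate addition–rearomatisation of quinone monoketals and para-quinol ethers with carbon, nitrogen and sulfur nucleophiles (formal meta functionalisation of phenols) and the intramolecular oxa-Michael addition of tethered alcohols to cyclohexadienones; their combination with a tertiary alcohol to close an aryl ether ring is the untested part. No new stereocentre remains, since C4 is not involved and the centres formed at C8 and C8a (24 and 25 may be epimer mixtures) are erased on aromatisation. The step needs oxidation of one phenol among four aryl oxygens (secured by silylation of the other three), para rather than ortho capture of methanol (the normal course for 4-alkylphenols, with C4a blocked), and 1,4- rather than 1,2-addition of the hydroxyl (only the 1,4-adduct has a low-energy exit by loss of methanol, and the tether can reach C8a but not C7).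

Step 18
Reactants: 26 the tris-silyl ether of step 17
Product: 27 (4R)-4-{5-hydroxy-7-[2-(4-hydroxyphenyl)ethyl]-2,2-dimethyl-8-prenyl-2H-chromen-6-yl}-7-[2-(4-hydroxyphenyl)ethyl]-2,2-dimethyl-8-prenylchroman-5-ol (CNP0103951.1)
Conditions: TBAF (3.5 equiv), AcOH (3.5 equiv), THF, 0 °C to rt
Reagents that add atoms: none
Why: Fluoride-mediated cleavage of the three aryl silyl ethers, buffered with acetic acid so that the chromene and the electron-rich phenoxides are not exposed to strong base.

**Compound list**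

1 | 4-vinylphenyl acetate | CC(=O)Oc1ccc(C=C)cc1 | starting material
2 | 4-vinylphenol | Oc1ccc(C=C)cc1 | intermediate
3 | triisopropyl(4-vinylphenoxy)silane | C=Cc1ccc(O[Si](C(C)C)(C(C)C)C(C)C)cc1 | intermediate
4 | 9-ArE-9-borabicyclo[3.3.1]nonane (THF stock solution) | CC(C)[Si](Oc1ccc(CCB2C3CCCC2CCC3)cc1)(C(C)C)C(C)C | intermediate
5 | 5-bromobenzene-1,3-diol | Oc1cc(O)cc(Br)c1 | starting material
6 | 5-ArE-benzene-1,3-diol | Oc1cc(O)cc(CCc2ccc(O[Si](C(C)C)(C(C)C)C(C)C)cc2)c1 | intermediate
7 | 7-ArE-2,2-dimethyl-2H-chromen-5-ol | CC1(C)C=Cc2c(O)cc(CCc3ccc(O[Si](C(C)C)(C(C)C)C(C)C)cc3)cc2O1 | intermediate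
8 | 7-ArE-2,2-dimethyl-5-(prenyloxy)-2H-chromene | CC(C)=CCOc1cc(CCc2ccc(O[Si](C(C)C)(C(C)C)C(C)C)cc2)cc2OC(C)(C)C=Cc12 | intermediate
9 | 7-ArE-2,2-dimethyl-6-(2-methylbut-3-en-2-yl)-2H-chromen-5(6H)-one (racemic at C6) | C=CC(C)(C)C1C(=O)C2=C(OC(C)(C)C=C2)C=C1CCc1ccc(O[Si](C(C)C)(C(C)C)C(C)C)cc1 | intermediate
10 | 7-ArE-2,2-dimethyl-8-prenyl-2H-chromen-5-ol | CC(C)=CCc1c(CCc2ccc(O[Si](C(C)C)(C(C)C)C(C)C)cc2)cc(O)c2C=CC(C)(C)Oc12 | intermediate
11 | 4-bromo-3-chlorophenol | Oc1ccc(Br)c(Cl)c1 | starting material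
12 | 3-chloro-4-prenylphenol | CC(C)=CCc1ccc(O)cc1Cl | intermediate
13 | 3-ArE-4-prenylphenol | CC(C)=CCc1ccc(O)cc1CCc1ccc(O[Si](C(C)C)(C(C)C)C(C)C)cc1 | intermediate
14 | 4-ArE-2-hydroxy-5-prenylbenzaldehyde | CC(C)=CCc1cc(C=O)c(O)cc1CCc1ccc(O[Si](C(C)C)(C(C)C)C(C)C)cc1 | intermediate
15 | 2-(allyloxy)-4-ArE-5-prenylbenzaldehyde | C=CCOc1cc(CCc2ccc(O[Si](C(C)C)(C(C)C)C(C)C)cc2)c(CC=C(C)C)cc1C=O | intermediate
16 | (E)-3-[2-(allyloxy)-4-ArE-5-prenylphenyl]prop-2-enal | C=CCOc1cc(CCc2ccc(O[Si](C(C)C)(C(C)C)C(C)C)cc2)c(CC=C(C)C)cc1/C=C/C=O | intermediate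
17 | (3S)-3-[2-(allyloxy)-4-ArE-5-prenylphenyl]-3-(7-ArE-5-hydroxy-2,2-dimethyl-8-prenyl-2H-chromen-6-yl)propanal | CC(C)=CCc1c(CCc2ccc(O[Si](C(C)C)(C(C)C)C(C)C)cc2)c([C@H](c2cc(CC=C(C)C)c(CCc3ccc(O[Si](C(C)C)(C(C)C)C(C)C)cc3)cc2OCC=C)CC=O)c(O)c2C=CC(C)(C)Oc12 | intermediate
18 | (4S)-4-[2-(allyloxy)-4-ArE-5-prenylphenyl]-5-ArE-8,8-dimethyl-6-prenyl-3,4-dihydro-2H,8H-pyrano[2,3-f]chromen-2-ol (both anomers) | CC(C)=CCc1c(CCc2ccc(O[Si](C(C)C)(C(C)C)C(C)C)cc2)c2c(OC(O)C[C@H]2c2cc(CC=C(C)C)c(CCc3ccc(O[Si](C(C)C)(C(C)C)C(C)C)cc3)cc2OCC=C)c2C=CC(C)(C)Oc12 | intermediate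
19 | (4S)-4-[2-(allyloxy)-4-ArE-5-prenylphenyl]-5-ArE-8,8-dimethyl-6-prenyl-3,4-dihydro-2H,8H-pyrano[2,3-f]chromen-2-one | CC(C)=CCc1c(CCc2ccc(O[Si](C(C)C)(C(C)C)C(C)C)cc2)c2c(OC(=O)C[C@H]2c2cc(CC=C(C)C)c(CCc3ccc(O[Si](C(C)C)(C(C)C)C(C)C)cc3)cc2OCC=C)c2C=CC(C)(C)Oc12 | intermediate
20 | (4S)-4-[2-(allyloxy)-4-ArE-5-prenylphenyl]-4-(7-ArE-5-hydroxy-2,2-dimethyl-8-prenyl-2H-chromen-6-yl)butan-2-one (present as its magnesium phenoxide) | CC(C)=CCc1c(CCc2ccc(O[Si](C(C)C)(C(C)C)C(C)C)cc2)c([C@H](c2cc(CC=C(C)C)c(CCc3ccc(O[Si](C(C)C)(C(C)C)C(C)C)cc3)cc2OCC=C)CC(C)=O)c(O)c2C=CC(C)(C)Oc12 | intermediate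
21 | (4S)-4-[2-(allyloxy)-4-ArE-5-prenylphenyl]-4-(7-ArE-5-hydroxy-2,2-dimethyl-8-prenyl-2H-chromen-6-yl)-2-methylbutan-2-ol | CC(C)=CCc1c(CCc2ccc(O[Si](C(C)C)(C(C)C)C(C)C)cc2)c([C@H](c2cc(CC=C(C)C)c(CCc3ccc(O[Si](C(C)C)(C(C)C)C(C)C)cc3)cc2OCC=C)CC(C)(C)O)c(O)c2C=CC(C)(C)Oc12 | intermediate
22 | (4S)-4-[2-(allyloxy)-4-ArE-5-prenylphenyl]-4-[7-ArE-5-(tert-butyldimethylsilyloxy)-2,2-dimethyl-8-prenyl-2H-chromen-6-yl]-2-methylbutan-2-ol | CC(C)=CCc1c(CCc2ccc(O[Si](C(C)C)(C(C)C)C(C)C)cc2)c([C@H](c2cc(CC=C(C)C)c(CCc3ccc(O[Si](C(C)C)(C(C)C)C(C)C)cc3)cc2OCC=C)CC(C)(C)O)c(O[Si](C)(C)C(C)(C)C)c2C=CC(C)(C)Oc12 | intermediate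
23 | (4S)-4-(4-ArE-2-hydroxy-5-prenylphenyl)-4-[7-ArE-5-(tert-butyldimethylsilyloxy)-2,2-dimethyl-8-prenyl-2H-chromen-6-yl]-2-methylbutan-2-ol | CC(C)=CCc1c(CCc2ccc(O[Si](C(C)C)(C(C)C)C(C)C)cc2)c([C@H](c2cc(CC=C(C)C)c(CCc3ccc(O[Si](C(C)C)(C(C)C)C(C)C)cc3)cc2O)CC(C)(C)O)c(O[Si](C)(C)C(C)(C)C)c2C=CC(C)(C)Oc12 | intermediate
24 | 5-ArE-2-{(1R)-1-[7-ArE-5-(tert-butyldimethylsilyloxy)-2,2-dimethyl-8-prenyl-2H-chromen-6-yl]-3-hydroxy-3-methylbutyl}-4-methoxy-4-prenylcyclohexa-2,5-dien-1-one (both epimers at the methoxy carbon) | CC(C)=CCc1c(CCc2ccc(O[Si](C(C)C)(C(C)C)C(C)C)cc2)c([C@H](C2=CC(OC)(CC=C(C)C)C(CCc3ccc(O[Si](C(C)C)(C(C)C)C(C)C)cc3)=CC2=O)CC(C)(C)O)c(O[Si](C)(C)C(C)(C)C)c2C=CC(C)(C)Oc12 | intermediate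
25 | (4R)-7-ArE-4-[7-ArE-5-(tert-butyldimethylsilyloxy)-2,2-dimethyl-8-prenyl-2H-chromen-6-yl]-8-methoxy-2,2-dimethyl-8-prenyl-3,4,8,8a-tetrahydro-2H-chromen-5-ol (epimers at C8 and C8a) | CC(C)=CCc1c(CCc2ccc(O[Si](C(C)C)(C(C)C)C(C)C)cc2)c([C@H]2CC(C)(C)OC3C2=C(O)C=C(CCc2ccc(O[Si](C(C)C)(C(C)C)C(C)C)cc2)C3(OC)CC=C(C)C)c(O[Si](C)(C)C(C)(C)C)c2C=CC(C)(C)Oc12 | intermediate
26 | (4R)-7-ArE-4-[7-ArE-5-(tert-butyldimethylsilyloxy)-2,2-dimethyl-8-prenyl-2H-chromen-6-yl]-2,2-dimethyl-8-prenylchroman-5-ol | CC(C)=CCc1c(CCc2ccc(O[Si](C(C)C)(C(C)C)C(C)C)cc2)c([C@H]2CC(C)(C)Oc3c(CC=C(C)C)c(CCc4ccc(O[Si](C(C)C)(C(C)C)C(C)C)cc4)cc(O)c32)c(O[Si](C)(C)C(C)(C)C)c2c1OC(C)(C)C=C2 | intermediate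
27 | (4R)-4-{5-hydroxy-7-[2-(4-hydroxyphenyl)ethyl]-2,2-dimethyl-8-prenyl-2H-chromen-6-yl}-7-[2-(4-hydroxyphenyl)ethyl]-2,2-dimethyl-8-prenylchroman-5-ol | CC(C)=CCc1c(CCc2ccc(O)cc2)c([C@H]2CC(C)(C)Oc3c(CC=C(C)C)c(CCc4ccc(O)cc4)cc(O)c32)c(O)c2c1OC(C)(C)C=C2 | target

**Step count and risks**

Total steps: 18. Longest linear sequence: 13 steps (1 to 27 by steps 1–6 and 12–18; equally by steps 1, 2 and 8–18).

Steps most likely to fail:

1. Step 17 (Proposed new method). The tertiary hydroxyl may add reversibly to the carbonyl carbon of dienone 24 instead of to C8a. Ionisation of that hemiketal would divert material by 1,2-shift of the prenyl group (dienone–phenol rearrangement) or by capture of methanol at C8a. Prolonged acid contact could also engage the chromene double bond of ring A. The fallback uses known chemistry, sets out from 10 and comes back at 27. Two molecules of 10 are joined head to tail under a BINOL-derived chiral phosphoric acid (for example TRIP, 10 mol%, toluene, −20 °C to rt, the catalyst enantiomer chosen for the R centre). Protonation of one chromene at C3 gives an ortho-quinone methide hydrogen-bonded to the phosphate, and C6 of the second molecule, its only free ring carbon, adds to C4. This is a Brønsted acid-catalysed Friedel–Crafts hydroarylation of a 2H-chromene, of the type known for phosphoric acid-catalysed arylation of ortho-hydroxystyrenes. It should give the bis(triisopropylsilyl) ether of the target F1, in which O1–C8a comes from the chromene and the C4–C6' bond and the stereocentre are formed together. TBAF/AcOH as in step 18 then gives 27.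

2. Step 12. Addition at C6 of 10, which is flanked by the hydroxyl and the arylethyl group, may be slow, so that an uncatalysed or acid-catalysed background addition erodes the facial selectivity. The fallback sets out from 10 and 16 and comes back at 19. It uses oxidative N-heterocyclic carbene catalysis: an aminoindanol-derived N-mesityl triazolium salt (10 mol%), K2CO3 and 3,3',5,5'-tetra-tert-butyldiphenoquinone in toluene at rt. This converts enal 16 into the α,β-unsaturated acyl azolium ion, O5 of 10 adds to its carbonyl group, and C6 is then delivered to the β-carbon within the complex ([3,3] shift of the Coates–Claisen type) before lactonisation. The carbon–carbon bond is thus formed intramolecularly and at the lactone oxidation level, which merges steps 12 and 13. No compound outside the list is formed (F0).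

3. Step 6. Ortho-dienone 9 may enolise to the 6-(2-methylbut-3-en-2-yl)phenol before the Cope shift, or lose the prenyl group, so that the allyl unit ends on the wrong carbon or is lost. The fallback sets out from 7 and comes back at 10. It replaces the sigmatropic shift by halogenation and cross-coupling. Bromination with tetrabutylammonium tribromide (CH2Cl2/MeOH, −20 °C) should go para to the free hydroxyl and give 8-bromo-7-ArE-2,2-dimethyl-2H-chromen-5-ol F2. Stille coupling with tributyl(3-methylbut-2-en-1-yl)stannane (Pd(PPh3)4, DMF, 80 °C) then gives 10.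

Further compounds
F1 | step 17 | (4R)-7-ArE-4-(7-ArE-5-hydroxy-2,2-dimethyl-8-prenyl-2H-chromen-6-yl)-2,2-dimethyl-8-prenylchroman-5-ol | CC(C)=CCc1c(CCc2ccc(O[Si](C(C)C)(C(C)C)C(C)C)cc2)c([C@H]2CC(C)(C)Oc3c(CC=C(C)C)c(CCc4ccc(O[Si](C(C)C)(C(C)C)C(C)C)cc4)cc(O)c32)c(O)c2c1OC(C)(C)C=C2
F0 | step 12 | none | none
F2 | step 6 | 8-bromo-7-ArE-2,2-dimethyl-2H-chromen-5-ol | CC1(C)C=Cc2c(O)cc(CCc3ccc(O[Si](C(C)C)(C(C)C)C(C)C)cc3)c(Br)c2O1
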